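## Analysis of the target

Rhoiptelol B (16) is a cyclic diarylheptanoid built on an oxane (tetrahydropyran) ring, numbered here O1, C2 to C6. The ring carries a guaiacyl (4-hydroxy-3-methoxyphenyl) group on C2, a secondary hydroxyl on C4 and, on C6, a side chain C7(OH)–C8H2 that ends in a 4-hydroxyphenyl ring. Its four stereocentres are 2R, 4S, 6S and 7S: the C2 aryl group and the C6 side chain are cis and both equatorial in the chair, the C4 hydroxyl is axial and so trans to both, and the C7 hydroxyl is syn to the C6–O1 bond when C5–C6–C7–C8 is drawn as a zigzag. The C2–O1 bond is a benzylic ether para to a phenolic oxygen. It can ionise under acid, open through a quinone methide once the phenol is free under basic conditions, and be cut by over-hydrogenolysis, so the phenols are best kept masked until a last, neutral step. The same lability makes C2 correctable, because the 2,6-cis diequatorial arrangement is the thermodynamic one, whereas C6, C7 and the axial C4 carbinol cannot be repaired by equilibration. The difficulty therefore lies at C6 and C4: the C6/C7 syn relationship is the one that a non-chelated α-oxygenated aldehyde does not give on its own, and the axial alcohol is the less stable C4 epimer. The strategy rests on reading the ring as the sum of a carbonyl unit, C6=O1 of an aldehyde that already holds C7 and C8, and a 2-oxygenated four-carbon diene, C2=C3–C4(O)=C5, whose terminus C2 bears the guaiacyl ring. The two pieces together contain every carbon of the target.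

## Retrosynthetic reasoning

**Protecting groups (16 to 15 to 14).** The last bonds cut are the two phenolic O–benzyl bonds of 15 and, one step before, the O–Si bond of the C7 silyl ether in 14. Benzyl ethers are chosen for the phenols because they survive every acidic, basic and hydridic step and fall under neutral hydrogenolysis. The silyl ether is removed first, while the phenols are still masked, so that no phenoxide is ever generated para to the C2–O1 bond under basic desilylation conditions.

**The C4 carbinol (14 to 13).** The C4–H bond is cut, leaving the oxan-4-one 13. This removes the least stable stereocentre from the plan and defers it to a point where the ring is a locked chair with two equatorial anchors, so that a bulky hydride reagent can only deliver the axial alcohol. A ketone at C4 is also exactly what a 2-oxygenated diene leaves behind.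

**The ring (13 to 12 to 3 + 11).** Ketone 13 is the hydrolysis product of the silyl enol ether 12. In 12 the bonds C5–C6 and O1–C2 are cut together, which is the retron of a hetero-Diels–Alder reaction between the 2-silyloxy diene 3 and the aldehyde 11. This cut is preferred to any single-bond ring closure because it forms both ring bonds and two stereocentres (C6 and C2) in one step from fragments of nearly equal size, and because C7 is brought in intact. The forward reaction has to choose the aldehyde face under the control of a chiral Lewis acid (specified in step 7) against the aldehyde's own bias, and has to proceed through the endo arrangement so that C2 and C6 end up cis.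

**The diene (3 to 2 to 1).** The O–Si bond of 3 is cut to give the enone 2, whose methyl group is its only enolisable position, so the diene can form as one regioisomer. The O–benzyl bond of 2 is then cut to give the commercial phenol 1. All four diene carbons and the guaiacyl ring come from 1.

**The aldehyde (11 to 9 to 8 to 7 to 4).** The aldehyde carbon of 11 is traced to the ester carbon of 9, the silyl ether of 9 to the hydroxy ester 8, and 8 to the hydroxy acid 7. The C–O bond at the stereocentre of 7 is traced to the C–N bond of the commercial amino acid derivative 4, because nitrous deamination of an α-amino acid proceeds with retention. In this way C7 is taken from the chiral pool, already in the S configuration and with the phenol already benzylated.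

## Alternatives that were turned down

**Alternative 1:** The disconnection is at C3–C4 and C4–C5, with C4 as the carbon of a dithiane that acts as a two-fold nucleophile. In the forward key step 2-(tert-butyldimethylsilyl)-1,3-dithiane A1, after lithiation, would open the racemic aryl oxirane A2 at its CH2 (C3). A 1,4 shift of silicon from carbon to the new C2 alkoxide (Brook rearrangement, triggered by a polar cosolvent) would regenerate a dithiane anion, which would open the side-chain epoxide A3 at C5 and give the open-chain dithiane A4.

- For: three components are joined in one flask and two C–C bonds are formed. C6 and C7 arrive fixed in A3, so the key step creates no stereocentre against a substrate bias. On this point it is stronger than the chosen route, whose key step is a mismatched pairing.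
- Against: no ring closes and C2 is formed as both epimers. Dithiane removal (by oxidising or thiophilic reagents that are poorly matched to electron-rich arenes), ring closure with control of C2 and the C4 reduction all still lie ahead. The electron-rich oxirane A2 is prone to attack at its benzylic carbon and to rearrangement. A3 requires the syn C6/C7 unit to be built beforehand over several steps, so the stereochemical problem is moved upstream rather than removed.
- Comparison: the chosen strategy forms one C–C bond instead of two in its key step, but it closes the ring, sets C6 and C2, and delivers the masked ketone 13 directly, from fragments that need two and four steps.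

**Alternative 2:** The disconnection is at C2–C3. C2 starts as the CH2 of a guaiacyl-type benzyl ether on the C6 oxygen and C3 as the terminal carbon of an enol acetate, as in A5. In the forward key step a quinone oxidant would abstract hydride from that benzylic ether CH2 to give an aryl-stabilised oxocarbenium ion. The enol acetate would attack it through a chair with the C6 substituent equatorial and give the 2,6-cis oxan-4-one A6.

- For: no pre-oxidised C2 is needed. The cis ring follows from the chair transition state. The C6 oxygen is installed before the cyclisation by an addition under chelation control, for which the syn C6/C7 relationship is the natural outcome. On C6 this alternative is therefore stronger than the chosen route.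
- Against: A5 contains four other benzylic CH2 groups (three benzyl ethers and C8), and the product A6 still has an oxidisable benzylic C2–H, so the oxidation must pick one site out of several. A5 needs roughly twice as many linear steps as either fragment of the chosen route (aldehyde, propargylation, etherification of a hindered secondary alcohol with an acid-sensitive benzylic electrophile, conversion of the alkyne into the enol acetate). A6 carries a secondary alkyl benzyl ether whose slower hydrogenolysis has to be forced next to the C2–O1 bond.
- Comparison: the chosen strategy offers in its place a ring construction free of redox chemoselectivity questions and a silyl group at C7 that is removed without touching C2–O1.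

**Alternative 3:** The disconnection is at O1–C2. In the forward key step acid would ionise the C2 carbinol of the open-chain diol A7 (both C2 epimers) to a guaiacyl-stabilised benzylic cation. The C6 hydroxyl would capture it through a chair with the aryl group equatorial and give the protected oxane A8.

- For: the step is stereoconvergent and C2 is set thermodynamically, which is more secure than the kinetic endo preference on which the chosen route relies. The chosen route can, however, also correct C2 at the stage of ketone 13 by reversible ring opening.
- Against: C4, C6 and C7 must all be set in an open chain, with the C6 hydroxyl free and the C4 and C7 hydroxyls differentiated as silyl ethers. That means a long linear sequence of acyclic stereocontrol and protecting-group operations. The ionising acid has to spare two silyl ethers, and elimination to the styrene competes. The key step forms one C–O bond and no C–C bond.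
- Comparison: the chosen strategy sets C4 last, by reagent control on a locked ring, and builds the skeleton convergently in the same step that closes the ring.

Key step: step 7

Remark on notation: ring positions are numbered as in the target (O1, C2 aryl-bearing, C4 oxygenated, C6 side-chain-bearing, C7 and C8 in the side chain) for all cyclic compounds. L is the doubly deprotonated tridentate Schiff base of 3-(1-adamantyl)-5-methylsalicylaldehyde and (1S,2R)-cis-1-amino-2-indanol, and CrCl(L) is its chromium chloride complex (trivalent chromium).

Assumption: CrCl(L) of the (1S,2R) series is taken to direct the diene to the Si face of the carbonyl of 11, as the mirror image of the Re-face preference of the (1R,2S) series with α-oxygenated aldehydes. If the sense were the opposite for this substrate, the enantiomeric ligand would be used and nothing else would change.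

## Route

Step 1
Reactants: 1 dehydrozingerone, (E)-4-(4-hydroxy-3-methoxyphenyl)but-3-en-2-one
Product: 2 (E)-4-[4-(benzyloxy)-3-methoxyphenyl]but-3-en-2-one
Conditions: BnBr, K2CO3, DMF, rt
Reagents that add atoms: benzyl bromide, BrCc1ccccc1
Why: Williamson ether synthesis on the phenoxide; the enone has no other site that reacts under carbonate, and the aryl benzyl ether should then survive every step up to the final hydrogenolysis.

Step 2
Reactants: 2 (E)-4-[4-(benzyloxy)-3-methoxyphenyl]but-3-en-2-one
Product: 3 triethyl{[(3E)-4-(4-benzyloxy-3-methoxyphenyl)buta-1,3-dien-2-yl]oxy}silane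
Conditions: Et3SiOTf, Et3N, Et2O, 0 °C
Reagents that add atoms: triethylsilyl trifluoromethanesulfonate, CC[Si](CC)(CC)OS(=O)(=O)C(F)(F)F
Why: Soft enolisation and O-silylation of a methyl ketone; the methyl group is the only enolisable position, so a single cross-conjugated 2-silyloxy diene should form with the E styrenyl bond untouched. The diene is to be used without chromatography on acidic silica.

Step 3
Reactants: 4 O-benzyl-L-tyrosine, (S)-2-amino-3-[4-(benzyloxy)phenyl]propanoic acid
Product: 7 (S)-3-[4-(benzyloxy)phenyl]-2-hydroxypropanoic acid, via α-diazonium carboxylate 5 (not isolated), via α-lactone 6 (not isolated)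
Conditions: NaNO2, 1 M H2SO4, 1,4-dioxane/H2O, 0 °C → rt
Reagents that add atoms: water, O
Why: Nitrous deamination (diazotisation) of an α-amino acid; the neighbouring carboxylate displaces nitrogen with inversion to give the α-lactone, which water opens with a second inversion, so the hydroxy acid should form with net retention (S).

Step 4
Reactants: 7 (S)-3-[4-(benzyloxy)phenyl]-2-hydroxypropanoic acid
Product: 8 methyl (S)-3-[4-(benzyloxy)phenyl]-2-hydroxypropanoate
Conditions: MeOH, H2SO4 (cat.), 50 °C
Reagents that add atoms: methanol, CO
Why: Fischer esterification; the stereocentre is not enolised under acid and the aryl benzyl ether is stable to catalytic acid in methanol.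

Step 5
Reactants: 8 methyl (S)-3-[4-(benzyloxy)phenyl]-2-hydroxypropanoate
Product: 9 methyl (S)-3-[4-(benzyloxy)phenyl]-2-[(tert-butyldimethylsilyl)oxy]propanoate
Conditions: TBSCl, imidazole, DMF, rt
Reagents that add atoms: tert-butyldimethylsilyl chloride, CC(C)(C)[Si](C)(C)Cl
Why: Imidazole-mediated silylation of a secondary alcohol; the bulky silyl ether is orthogonal to the benzyl ethers and should help the later aldehyde keep its configuration.

Step 6
Reactants: 9 methyl (S)-3-[4-(benzyloxy)phenyl]-2-[(tert-butyldimethylsilyl)oxy]propanoate
Product: 11 (S)-3-[4-(benzyloxy)phenyl]-2-[(tert-butyldimethylsilyl)oxy]propanal, via aluminium hemiacetal 10 (not isolated)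
Conditions: i-Bu2AlH (1.1 equiv), CH2Cl2, −78 °C; then MeOH, aq. KNaC4H4O6
Reagents that add atoms: none
Why: Partial reduction of an α-silyloxy ester; the tetrahedral aluminium hemiacetal is stable at −78 °C and releases the aldehyde only on work-up, which should suppress over-reduction. The aldehyde is to be used at once and without chromatography so that C7 stays intact.

Step 7
Reactants: 3 triethyl{[(3E)-4-(4-benzyloxy-3-methoxyphenyl)buta-1,3-dien-2-yl]oxy}silane; 11 (S)-3-[4-(benzyloxy)phenyl]-2-[(tert-butyldimethylsilyl)oxy]propanal
Product: 12 (2R,6S)-2-[4-(benzyloxy)-3-methoxyphenyl]-6-{(1S)-2-[4-(benzyloxy)phenyl]-1-[(tert-butyldimethylsilyl)oxy]ethyl}-4-[(triethylsilyl)oxy]-5,6-dihydro-2H-pyran (2,6-cis)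
Conditions: CrCl(L) (10 mol%), 4 Å MS, t-BuOMe (minimal volume), rt; 3 in excess (1.5 equiv)
Reagents that add atoms: none
Why: Hetero-Diels–Alder reaction: CrCl(L) binds the aldehyde oxygen of 11 anti to the C7 substituent, and the 2-silyloxy diene 3 adds in its s-cis form through a concerted but asynchronous [4+2] transition state in which the nucleophilic enol-ether CH2 (C5) bonds to the carbonyl carbon (C6) ahead of the union of the carbonyl oxygen (O1) with the styrenyl terminus (C2). The closest known reaction type is the catalytic asymmetric hetero-Diels–Alder reaction of aldehydes, α-oxygenated chiral ones included, with 4-substituted 2-silyloxy-1,3-dienes under tridentate Schiff-base chromium chloride catalysis. The oxane ring is closed by the intermolecular cycloaddition itself, both ring bonds forming in one event and not by cyclisation of a preformed chain; the C3=C4 silyl enol ether that remains is the masked C4 ketone. C6 is set by the catalyst, which shields the Re face of the bound carbonyl so that C5 arrives on the Si face (6S). C2 is set by the endo placement of the aldehyde substituent together with the E geometry of the diene, which puts H2 and H6 on the same face and so gives the 2,6-cis ring (2R). C7 comes from 11 unchanged, since the medium is neither basic nor protic. Regioselectivity is secured by the polarity of the diene, whose only nucleophilic terminus is the enol-ether CH2; the facial selectivity is not secured by the substrate, because the non-chelated α-silyloxy aldehyde on its own prefers the 6,7-anti (Felkin–Anh) adduct and the catalyst has to override this in favour of the required 6,7-syn product.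

Step 8
Reactants: 12 the 2,6-cis dihydropyran silyl enol ether of step 7
Product: 13 (2R,6S)-2-[4-(benzyloxy)-3-methoxyphenyl]-6-{(1S)-2-[4-(benzyloxy)phenyl]-1-[(tert-butyldimethylsilyl)oxy]ethyl}oxan-4-one
Conditions: CF3CO2H (cat.), moist CH2Cl2, 0 °C
Reagents that add atoms: none
Why: Protodesilylation of a triethylsilyl enol ether (protonation at C3, loss of silicon from oxygen), which should be far faster than cleavage of the secondary tert-butyldimethylsilyl ether. C2 is the only centre that could epimerise, by reversible ring opening, and the 2,6-cis diequatorial ketone is the thermodynamic isomer.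

Step 9
Reactants: 13 (2R,6S)-2-[4-(benzyloxy)-3-methoxyphenyl]-6-{(1S)-2-[4-(benzyloxy)phenyl]-1-[(tert-butyldimethylsilyl)oxy]ethyl}oxan-4-one
Product: 14 (2R,4S,6S)-2-[4-(benzyloxy)-3-methoxyphenyl]-6-{(1S)-2-[4-(benzyloxy)phenyl]-1-[(tert-butyldimethylsilyl)oxy]ethyl}oxan-4-ol
Conditions: LiBH(s-Bu)3, THF, −78 °C; then H2O
Reagents that add atoms: none
Why: Diastereoselective ketone reduction; the oxanone sits in a chair with both C2 and C6 substituents equatorial, and the bulky trialkylborohydride attacks along the less hindered equatorial trajectory, so the new C4 hydroxyl should be axial (4S) and trans to both substituents.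

Step 10
Reactants: 14 (2R,4S,6S)-2-[4-(benzyloxy)-3-methoxyphenyl]-6-{(1S)-2-[4-(benzyloxy)phenyl]-1-[(tert-butyldimethylsilyl)oxy]ethyl}oxan-4-ol
Product: 15 (2R,4S,6S)-2-[4-(benzyloxy)-3-methoxyphenyl]-6-{(1S)-2-[4-(benzyloxy)phenyl]-1-hydroxyethyl}oxan-4-ol
Conditions: Bu4NF, THF, 0 °C → rt
Reagents that add atoms: none
Why: Fluoride cleavage of a silyl ether; it is carried out while both phenols are still benzylated, so no phenoxide para to the C2–O1 bond is exposed to the basic fluoride.

Step 11
Reactants: 15 (2R,4S,6S)-2-[4-(benzyloxy)-3-methoxyphenyl]-6-{(1S)-2-[4-(benzyloxy)phenyl]-1-hydroxyethyl}oxan-4-ol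
Product: 16 rhoiptelol B, (2R,4S,6S)-2-(4-hydroxy-3-methoxyphenyl)-6-[(1S)-1-hydroxy-2-(4-hydroxyphenyl)ethyl]oxan-4-ol
Conditions: H2 (1 atm), 10% Pd/C, EtOAc, rt
Reagents that add atoms: none
Why: Hydrogenolysis of two aryl benzyl ethers under neutral conditions; phenolic O–benzyl bonds should cleave much faster than the secondary benzylic C2–O1 bond of the ring, and the reaction is to be stopped as soon as 15 is consumed.

## Compound list

1 | dehydrozingerone, (E)-4-(4-hydroxy-3-methoxyphenyl)but-3-en-2-one | COc1cc(/C=C/C(C)=O)ccc1O | starting material
2 | (E)-4-[4-(benzyloxy)-3-methoxyphenyl]but-3-en-2-one | COc1cc(/C=C/C(C)=O)ccc1OCc1ccccc1 | intermediate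
3 | triethyl{[(3E)-4-(4-benzyloxy-3-methoxyphenyl)buta-1,3-dien-2-yl]oxy}silane | COc1cc(/C=C/C(=C)O[Si](CC)(CC)CC)ccc1OCc1ccccc1 | intermediate
4 | O-benzyl-L-tyrosine, (S)-2-amino-3-[4-(benzyloxy)phenyl]propanoic acid | N[C@@H](Cc1ccc(OCc2ccccc2)cc1)C(=O)O | starting material
5 | (S)-2-[4-(benzyloxy)phenyl]-1-carboxylatoethanediazonium (α-diazonium carboxylate, zwitterion) | N#[N+][C@@H](Cc1ccc(OCc2ccccc2)cc1)C(=O)[O-] | intermediate
6 | (R)-3-[4-(benzyloxy)benzyl]oxiran-2-one (α-lactone) | O=C1O[C@@H]1Cc1ccc(OCc2ccccc2)cc1 | intermediate
7 | (S)-3-[4-(benzyloxy)phenyl]-2-hydroxypropanoic acid | O[C@@H](Cc1ccc(OCc2ccccc2)cc1)C(=O)O | intermediate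
8 | methyl (S)-3-[4-(benzyloxy)phenyl]-2-hydroxypropanoate | O[C@@H](Cc1ccc(OCc2ccccc2)cc1)C(=O)OC | intermediate
9 | methyl (S)-3-[4-(benzyloxy)phenyl]-2-[(tert-butyldimethylsilyl)oxy]propanoate | CC(C)(C)[Si](C)(C)O[C@@H](Cc1ccc(OCc2ccccc2)cc1)C(=O)OC | intermediate
10 | {(2S)-3-[4-(benzyloxy)phenyl]-2-[(tert-butyldimethylsilyl)oxy]-1-methoxypropoxy}bis(2-methylpropyl)aluminium (aluminium hemiacetal, both C1 epimers) | COC(O[Al](CC(C)C)CC(C)C)[C@@H](O[Si](C)(C)C(C)(C)C)Cc1ccc(OCc2ccccc2)cc1 | intermediate
11 | (S)-3-[4-(benzyloxy)phenyl]-2-[(tert-butyldimethylsilyl)oxy]propanal | O=C[C@@H](O[Si](C)(C)C(C)(C)C)Cc1ccc(OCc2ccccc2)cc1 | intermediate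
12 | (2R,6S)-2-[4-(benzyloxy)-3-methoxyphenyl]-6-{(1S)-2-[4-(benzyloxy)phenyl]-1-[(tert-butyldimethylsilyl)oxy]ethyl}-4-[(triethylsilyl)oxy]-5,6-dihydro-2H-pyran | COc1cc([C@H]2C=C(O[Si](CC)(CC)CC)C[C@@H]([C@@H](O[Si](C)(C)C(C)(C)C)Cc3ccc(OCc4ccccc4)cc3)O2)ccc1OCc1ccccc1 | intermediate
13 | (2R,6S)-2-[4-(benzyloxy)-3-methoxyphenyl]-6-{(1S)-2-[4-(benzyloxy)phenyl]-1-[(tert-butyldimethylsilyl)oxy]ethyl}oxan-4-one | COc1cc([C@H]2CC(=O)C[C@@H]([C@@H](O[Si](C)(C)C(C)(C)C)Cc3ccc(OCc4ccccc4)cc3)O2)ccc1OCc1ccccc1 | intermediate
14 | (2R,4S,6S)-2-[4-(benzyloxy)-3-methoxyphenyl]-6-{(1S)-2-[4-(benzyloxy)phenyl]-1-[(tert-butyldimethylsilyl)oxy]ethyl}oxan-4-ol | COc1cc([C@H]2C[C@H](O)C[C@@H]([C@@H](O[Si](C)(C)C(C)(C)C)Cc3ccc(OCc4ccccc4)cc3)O2)ccc1OCc1ccccc1 | intermediate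
15 | (2R,4S,6S)-2-[4-(benzyloxy)-3-methoxyphenyl]-6-{(1S)-2-[4-(benzyloxy)phenyl]-1-hydroxyethyl}oxan-4-ol | COc1cc([C@H]2C[C@H](O)C[C@@H]([C@@H](O)Cc3ccc(OCc4ccccc4)cc3)O2)ccc1OCc1ccccc1 | intermediate
16 | rhoiptelol B, (2R,4S,6S)-2-(4-hydroxy-3-methoxyphenyl)-6-[(1S)-1-hydroxy-2-(4-hydroxyphenyl)ethyl]oxan-4-ol | COc1cc([C@H]2C[C@H](O)C[C@@H]([C@@H](O)Cc3ccc(O)cc3)O2)ccc1O | target

## Step count and risk

Total: 11 steps. Longest linear sequence: 9 steps (steps 3 to 11, from 4); the diene branch (steps 1 and 2) joins at step 7.

**Step 7 (key step).** The most likely failure is poor facial selectivity at C6. The pairing is mismatched: the catalyst's preferred face is opposite to the face that the α-silyloxy aldehyde prefers under single-point activation, so the 6,7-anti isomer can compete. A second failure mode is slow cycloaddition of the α-branched aldehyde, which gives time for hydrolysis of the diene. The fallback sets out from 3 and 11 and replaces catalyst control by substrate control. A Mukaiyama aldol addition promoted by Me2AlCl (2.5 equiv, CH2Cl2, −78 °C), in which aluminium bridges the aldehyde oxygen and the C7 silyloxy oxygen, should give the chelation-controlled syn β-hydroxy enone (1E,5S,6S)-1-[4-(benzyloxy)-3-methoxyphenyl]-7-[4-(benzyloxy)phenyl]-6-[(tert-butyldimethylsilyl)oxy]-5-hydroxyhept-1-en-3-one F1. Acid-catalysed oxa-Michael ring closure (Amberlyst-15, CH2Cl2, rt) would then equilibrate to the 2,6-cis ketone, and the route is rejoined at 13. In this fallback the required syn relationship is the natural outcome of chelation and C2 is set thermodynamically.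

**Step 6.** Over-reduction to the primary alcohol, or epimerisation at the α-carbon during work-up, may occur, because the tetrahedral intermediate collapses early if the temperature rises and the α-hydrogen of an α-oxygenated aldehyde is acidic. The fallback sets out from 9. Full reduction (LiBH4, THF, 0 °C) should give (S)-3-[4-(benzyloxy)phenyl]-2-[(tert-butyldimethylsilyl)oxy]propan-1-ol F2, and buffered oxidation (Dess–Martin periodinane, NaHCO3, CH2Cl2, 0 °C) returns to the route at 11.

**Step 9.** Incomplete equatorial attack (erosion of the axial/equatorial ratio) or base-induced ring opening by β-elimination of O1 may occur if the hydride acts as a base on the ketone. The fallback sets out from 13. Reduction with NaBH4 (MeOH, −20 °C), which attacks axially, should give the equatorial alcohol (2R,4R,6S)-2-[4-(benzyloxy)-3-methoxyphenyl]-6-{(1S)-2-[4-(benzyloxy)phenyl]-1-[(tert-butyldimethylsilyl)oxy]ethyl}oxan-4-ol F3. Mitsunobu inversion (4-nitrobenzoic acid, PPh3, DIAD, THF) should give the axial ester (2R,4S,6S)-2-[4-(benzyloxy)-3-methoxyphenyl]-6-{(1S)-2-[4-(benzyloxy)phenyl]-1-[(tert-butyldimethylsilyl)oxy]ethyl}oxan-4-yl 4-nitrobenzoate F4. Methanolysis (K2CO3, MeOH) returns to the route at 14.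

**Step 11.** Over-reduction may occur, namely hydrogenolysis of the benzylic C2–O1 bond with opening of the ring, because the electron-rich guaiacyl group activates that bond on the palladium surface. The fallback sets out from 15 and replaces surface hydrogenolysis by single-electron-transfer debenzylation with LiC10H8 (lithium naphthalenide, excess, THF, −25 °C). The unsubstituted phenyl rings of the benzyl groups are better electron acceptors than the oxygenated arenes, and each expels a phenoxide, a far better leaving group than the ring alkoxide. Aqueous work-up returns to the route at 16. This fallback makes no new compound (entered as F0).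

## Further compounds

F1 | step 7 | (1E,5S,6S)-1-[4-(benzyloxy)-3-methoxyphenyl]-7-[4-(benzyloxy)phenyl]-6-[(tert-butyldimethylsilyl)oxy]-5-hydroxyhept-1-en-3-one | COc1cc(/C=C/C(=O)C[C@H](O)[C@@H](O[Si](C)(C)C(C)(C)C)Cc2ccc(OCc3ccccc3)cc2)ccc1OCc1ccccc1
F2 | step 6 | (S)-3-[4-(benzyloxy)phenyl]-2-[(tert-butyldimethylsilyl)oxy]propan-1-ol | OC[C@@H](O[Si](C)(C)C(C)(C)C)Cc1ccc(OCc2ccccc2)cc1
F3 | step 9 | (2R,4R,6S)-2-[4-(benzyloxy)-3-methoxyphenyl]-6-{(1S)-2-[4-(benzyloxy)phenyl]-1-[(tert-butyldimethylsilyl)oxy]ethyl}oxan-4-ol | COc1cc([C@H]2C[C@@H](O)C[C@@H]([C@@H](O[Si](C)(C)C(C)(C)C)Cc3ccc(OCc4ccccc4)cc3)O2)ccc1OCc1ccccc1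
F4 | step 9 | (2R,4S,6S)-2-[4-(benzyloxy)-3-methoxyphenyl]-6-{(1S)-2-[4-(benzyloxy)phenyl]-1-[(tert-butyldimethylsilyl)oxy]ethyl}oxan-4-yl 4-nitrobenzoate | COc1cc([C@H]2C[C@H](OC(=O)c3ccc(cc3)[N+](=O)[O-])C[C@@H]([C@@H](O[Si](C)(C)C(C)(C)C)Cc3ccc(OCc4ccccc4)cc3)O2)ccc1OCc1ccccc1
F0 | step 11 | none | none
A1 | alternative 1 | 2-(tert-butyldimethylsilyl)-1,3-dithiane | CC(C)(C)[Si](C)(C)C1SCCCS1
A2 | alternative 1 | 2-[4-(benzyloxy)-3-methoxyphenyl]oxirane (racemic) | COc1cc(C2CO2)ccc1OCc1ccccc1
A3 | alternative 1 | (2S)-2-{(1S)-1-(benzyloxy)-2-[4-(benzyloxy)phenyl]ethyl}oxirane | C1O[C@@H]1[C@@H](OCc1ccccc1)Cc1ccc(OCc2ccccc2)cc1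
A4 | alternative 1 | (2S,3S)-3-(benzyloxy)-1-{2-[2-(4-benzyloxy-3-methoxyphenyl)-2-[(tert-butyldimethylsilyl)oxy]ethyl]-1,3-dithian-2-yl}-4-[4-(benzyloxy)phenyl]butan-2-ol (both epimers at the silyloxy carbon) | COc1cc(C(O[Si](C)(C)C(C)(C)C)CC2(C[C@H](O)[C@@H](OCc3ccccc3)Cc3ccc(OCc4ccccc4)cc3)SCCCS2)ccc1OCc1ccccc1
A5 | alternative 2 | (4S,5S)-5-(benzyloxy)-4-{[4-(benzyloxy)-3-methoxyphenyl]methoxy}-6-[4-(benzyloxy)phenyl]hex-1-en-2-yl acetate | COc1cc(CO[C@@H](CC(=C)OC(C)=O)[C@@H](OCc2ccccc2)Cc2ccc(OCc3ccccc3)cc2)ccc1OCc1ccccc1
A6 | alternative 2 | (2R,6S)-2-[4-(benzyloxy)-3-methoxyphenyl]-6-{(1S)-1-(benzyloxy)-2-[4-(benzyloxy)phenyl]ethyl}oxan-4-one | COc1cc([C@H]2CC(=O)C[C@@H]([C@@H](OCc3ccccc3)Cc3ccc(OCc4ccccc4)cc3)O2)ccc1OCc1ccccc1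
A7 | alternative 3 | (3S,5S,6S)-1-[4-(benzyloxy)-3-methoxyphenyl]-7-[4-(benzyloxy)phenyl]-3,6-bis[(tert-butyldimethylsilyl)oxy]heptane-1,5-diol (both C1 epimers) | COc1cc(C(O)C[C@H](O[Si](C)(C)C(C)(C)C)C[C@H](O)[C@@H](O[Si](C)(C)C(C)(C)C)Cc2ccc(OCc3ccccc3)cc2)ccc1OCc1ccccc1
A8 | alternative 3 | (2R,4S,6S)-2-[4-(benzyloxy)-3-methoxyphenyl]-6-{(1S)-2-[4-(benzyloxy)phenyl]-1-[(tert-butyldimethylsilyl)oxy]ethyl}-4-[(tert-butyldimethylsilyl)oxy]oxane | COc1cc([C@H]2C[C@H](O[Si](C)(C)C(C)(C)C)C[C@@H]([C@@H](O[Si](C)(C)C(C)(C)C)Cc3ccc(OCc4ccccc4)cc3)O2)ccc1OCc1ccccc1
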